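The route rests on the cis C3=C4 alkene of the 2,2-dimethyl-2H-pyran ring fused to the acylphloroglucinol core. Both carbons are CH, C4 on the ring-fusion carbon C4a and C3 on the oxygen-bearing CMe2 carbon, so the pyran is the ring-closing metathesis product of a C-vinyl group and an O-(2-methylbut-3-en-2-yl) ether. The precursor is 2,4,6-trihydroxybenzophenone carrying the vinyl group at C3 and the tertiary allyl ether on the para oxygen; one metathesis closes the pyran with unambiguous regiochemistry and loses only ethylene. C-Alkylation with an Evans-derived side-chain iodide, a ligand-controlled palladium dearomative prenylation that creates the quaternary carbon, and ester hydrolysis complete the target.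

Key step: step 5

Remark: 21 and 22 are written in the enol tautomer of the target structure (7-hydroxy-5-oxo); the sense of induction of the Trost ligand in step 11 is assumed, and the enantiomeric ligand would be used should the assay show the opposite.

Step 1
Reactants: 1 (2,4,6-trihydroxyphenyl)(phenyl)methanone
Product: 2 (2,4,6-trihydroxy-3-iodophenyl)(phenyl)methanone
Conditions: N-iodosuccinimide (1.0 equiv), MeCN, −20 to 0 °C
Reagents that add atoms: N-iodosuccinimide, O=C1CCC(=O)N1I
Why: Electrophilic aromatic iodination of the strongly activated phloroglucinol ring, in which the two unsubstituted ring carbons of 1 are equivalent, so one equivalent of reagent at low temperature should give the mono-iodide without a regiochemical question.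

Step 2
Reactants: 2 (2,4,6-trihydroxy-3-iodophenyl)(phenyl)methanone; 3 tributyl(vinyl)stannane
Product: 4 (3-ethenyl-2,4,6-trihydroxyphenyl)(phenyl)methanone
Conditions: Pd(PPh3)4 (5 mol %), BHT (trace), DMF, 70 °C
Reagents that add atoms: none
Why: Stille cross-coupling, in which oxidative addition of the aryl iodide to zerovalent palladium, vinyl transfer from tin and reductive elimination proceed under neutral conditions that leave the hydrogen-bonded phenols untouched.

Step 3
Reactants: 4 (3-ethenyl-2,4,6-trihydroxyphenyl)(phenyl)methanone; 5 3-chloro-3-methylbut-1-yne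
Product: 6 {3-ethenyl-2,6-dihydroxy-4-[(2-methylbut-3-yn-2-yl)oxy]phenyl}(phenyl)methanone
Conditions: DBU (1.3 equiv), CuCl2·2H2O (1 mol %), MeCN, −5 to 0 °C
Reagents that add atoms: none
Why: Copper-catalysed propargylic etherification of a phenol with a tertiary propargylic chloride through a copper allenylidene, selective for the 4-hydroxyl because it is para to the benzoyl group, the most acidic, and the only one not held in a hydrogen bond to the ketone.

Step 4
Reactants: 6 {3-ethenyl-2,6-dihydroxy-4-[(2-methylbut-3-yn-2-yl)oxy]phenyl}(phenyl)methanone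
Product: 7 {3-ethenyl-2,6-dihydroxy-4-[(2-methylbut-3-en-2-yl)oxy]phenyl}(phenyl)methanone
Conditions: H2 (1 atm, stopped after one equivalent), Lindlar catalyst (Pd on CaCO3 poisoned with Pb(OAc)2), quinoline, EtOAc, 20 °C
Reagents that add atoms: none
Why: Lindlar semi-hydrogenation, which stops at the alkene for the terminal alkyne while the conjugated aryl vinyl group is reduced much more slowly on the poisoned catalyst.

Step 5
Reactants: 7 {3-ethenyl-2,6-dihydroxy-4-[(2-methylbut-3-en-2-yl)oxy]phenyl}(phenyl)methanone
Product: 8 (5,7-dihydroxy-2,2-dimethyl-2H-chromen-6-yl)(phenyl)methanone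
Conditions: second-generation Grubbs catalyst (H2IMes)(PCy3)Cl2Ru=CHPh (5 mol %), CH2Cl2 (0.005 M), 40 °C
Reagents that add atoms: none
Why: The ruthenium benzylidene initiates at the unhindered aryl vinyl group to give a styrenyl carbene chelated by the adjacent ether oxygen, which adds to the pendant 1,1-dimethylallyl alkene in a [2+2] cycloaddition, and the ruthenacyclobutane collapses by cycloreversion (Chauvin mechanism) to the chromene and a ruthenium methylidene that leaves as ethylene in the next turnover. The closest known reaction type is the ring-closing metathesis of 2-vinylaryl allyl and 1,1-dimethylallyl ethers to 2H-chromenes. The six-membered 2H-pyran ring is closed by intramolecular alkene metathesis between two terminal vinyl groups, and the ring size enforces the cis geometry of the new C3=C4 bond. No stereocentre is formed. The step needs ring closure to win over oligomerisation and over thermal Claisen rearrangement of the tertiary allyl aryl ether: high dilution, the gem-dimethyl group (Thorpe–Ingold effect) and a temperature of 40 °C should secure this, 7 contains no other alkene, and both phenols are tied up in hydrogen bonds to the benzoyl group.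

Step 6
Reactants: 9 (4S)-4-benzyl-1,3-oxazolidin-2-one; 10 3-methylbut-2-enoyl chloride
Product: 12 (4S)-4-benzyl-3-(3-methylbut-2-enoyl)-1,3-oxazolidin-2-one, via lithium oxazolidinide 11 (not isolated)
Conditions: n-BuLi (1.0 equiv), THF, −78 °C; then 10, −78 to 0 °C
Reagents that add atoms: none
Why: N-Acylation of the lithiated Evans oxazolidinone with the acid chloride at low temperature, which attaches the auxiliary without touching its stereocentre.

Step 7
Reactants: 12 (4S)-4-benzyl-3-(3-methylbut-2-enoyl)-1,3-oxazolidin-2-one; 13 methyl (2E)-4-bromo-2-methylbut-2-enoate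
Product: 15 methyl (2E,5S)-5-{[(4S)-4-benzyl-2-oxo-1,3-oxazolidin-3-yl]carbonyl}-2,6-dimethylhepta-2,6-dienoate, via sodium dienolate 14 (not isolated)
Conditions: NaN(SiMe3)2 (1.1 equiv), THF, −78 °C; then 13 (1.3 equiv), −78 to −40 °C
Reagents that add atoms: none
Why: Evans asymmetric alkylation in its deconjugative form, in which γ-deprotonation gives the sodium-chelated Z dienolate that attacks the allylic bromide in an SN2 reaction through its α-carbon on the face opposite the benzyl group, so that the S stereocentre and the isopropenyl group arise together.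

Step 8
Reactants: 15 methyl (2E,5S)-5-{[(4S)-4-benzyl-2-oxo-1,3-oxazolidin-3-yl]carbonyl}-2,6-dimethylhepta-2,6-dienoate
Product: 16 methyl (2E,5S)-5-(hydroxymethyl)-2,6-dimethylhepta-2,6-dienoate
Conditions: NaBH4 (4 equiv), THF/H2O (4:1), 0 to 20 °C
Reagents that add atoms: none
Why: Reductive cleavage of the N-acyl oxazolidinone by borohydride, which attacks the activated imide carbonyl but not the conjugated methyl ester, should release the primary alcohol without epimerisation and return the auxiliary 9.

Step 9
Reactants: 16 methyl (2E,5S)-5-(hydroxymethyl)-2,6-dimethylhepta-2,6-dienoate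
Product: 17 methyl (2E,5S)-5-(iodomethyl)-2,6-dimethylhepta-2,6-dienoate
Conditions: I2, PPh3, imidazole, CH2Cl2, 0 to 20 °C
Reagents that add atoms: iodine, II
Why: Appel-type iodination, an SN2 displacement of the phosphonium-activated primary hydroxyl that does not involve the adjacent stereocentre.

Step 10
Reactants: 8 (5,7-dihydroxy-2,2-dimethyl-2H-chromen-6-yl)(phenyl)methanone; 17 methyl (2E,5S)-5-(iodomethyl)-2,6-dimethylhepta-2,6-dienoate
Product: 19 methyl (2E,5R)-5-[(6-benzoyl-5,7-dihydroxy-2,2-dimethyl-2H-chromen-8-yl)methyl]-2,6-dimethylhepta-2,6-dienoate, via disodium bisphenoxide 18 (not isolated)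
Conditions: 8 (2 equiv), NaH (4 equiv), toluene/THF (5:1), 0 to 20 °C; then 17 (1 equiv), 80 °C; aqueous NH4Cl work-up
Reagents that add atoms: none
Why: C-Alkylation of an ambident phloroglucinol-type phenoxide, in which the tightly ion-paired sodium salt in a non-polar medium should react with the soft primary iodide through C8, the only free ring carbon and ortho and para to the two oxido groups, while the stereocentre of 17 is carried over unchanged (its descriptor becomes R only through the change in substituent priorities).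

Step 11
Reactants: 19 methyl (2E,5R)-5-[(6-benzoyl-5,7-dihydroxy-2,2-dimethyl-2H-chromen-8-yl)methyl]-2,6-dimethylhepta-2,6-dienoate; 20 3-methylbut-2-en-1-yl acetate
Product: 21 methyl (2E,5R)-5-{[(8S)-6-benzoyl-7-hydroxy-2,2-dimethyl-8-(3-methylbut-2-en-1-yl)-5-oxo-5,8-dihydro-2H-chromen-8-yl]methyl}-2,6-dimethylhepta-2,6-dienoate
Conditions: Pd2(dba)3·CHCl3 (2.5 mol %), (R,R)-DACH-phenyl Trost ligand (7.5 mol %), Cs2CO3 (1.1 equiv), THF, 0 to 20 °C
Reagents that add atoms: none
Why: Tsuji–Trost allylic alkylation run as an asymmetric alkylative dearomatisation, in which the phenoxide attacks the 1,1-dimethylallyl palladium cation at its unsubstituted terminus through the substituted carbon C8, O-prenyl ethers being returned to the cation by re-ionisation, and the chiral ligand pocket selects the face of C8 so that the S quaternary centre is set by the catalyst and not by the remote side-chain stereocentre.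

Step 12
Reactants: 21 methyl (2E,5R)-5-{[(8S)-6-benzoyl-7-hydroxy-2,2-dimethyl-8-(3-methylbut-2-en-1-yl)-5-oxo-5,8-dihydro-2H-chromen-8-yl]methyl}-2,6-dimethylhepta-2,6-dienoate
Product: 22 (2E,5R)-5-{[(8S)-6-benzoyl-7-hydroxy-2,2-dimethyl-8-(3-methylbut-2-en-1-yl)-5-oxo-5,8-dihydro-2H-chromen-8-yl]methyl}-2,6-dimethylhepta-2,6-dienoic acid
Conditions: LiOH·H2O (5 equiv), THF/MeOH/H2O (3:1:1), 20 °C; then 1 M HCl to pH 3 at 0 °C
Reagents that add atoms: lithium hydroxide, [Li+].[OH-]
Why: Saponification of the methyl ester, during which the acidic enolised triketone is held as its delocalised enolate, which protects the benzoyl group against retro-Claisen cleavage, and no stereocentre is epimerisable.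

Compound list
1 | (2,4,6-trihydroxyphenyl)(phenyl)methanone (2,4,6-trihydroxybenzophenone) | O=C(c1ccccc1)c1c(O)cc(O)cc1O | starting material
2 | (2,4,6-trihydroxy-3-iodophenyl)(phenyl)methanone | O=C(c1ccccc1)c1c(O)cc(O)c(I)c1O | intermediate
3 | tributyl(vinyl)stannane | C=C[Sn](CCCC)(CCCC)CCCC | starting material
4 | (3-ethenyl-2,4,6-trihydroxyphenyl)(phenyl)methanone | O=C(c1ccccc1)c1c(O)cc(O)c(C=C)c1O | intermediate
5 | 3-chloro-3-methylbut-1-yne | C#CC(C)(C)Cl | starting material
6 | {3-ethenyl-2,6-dihydroxy-4-[(2-methylbut-3-yn-2-yl)oxy]phenyl}(phenyl)methanone | O=C(c1ccccc1)c1c(O)cc(OC(C)(C)C#C)c(C=C)c1O | intermediate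
7 | {3-ethenyl-2,6-dihydroxy-4-[(2-methylbut-3-en-2-yl)oxy]phenyl}(phenyl)methanone | O=C(c1ccccc1)c1c(O)cc(OC(C)(C)C=C)c(C=C)c1O | intermediate
8 | (5,7-dihydroxy-2,2-dimethyl-2H-chromen-6-yl)(phenyl)methanone | O=C(c1ccccc1)c1c(O)cc2OC(C)(C)C=Cc2c1O | intermediate
9 | (4S)-4-benzyl-1,3-oxazolidin-2-one | O=C1N[C@@H](Cc2ccccc2)CO1 | starting material
10 | 3-methylbut-2-enoyl chloride | CC(C)=CC(=O)Cl | starting material
11 | lithium (4S)-4-benzyl-2-oxo-1,3-oxazolidin-3-ide | O=C1[N-][C@@H](Cc2ccccc2)CO1.[Li+] | intermediate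
12 | (4S)-4-benzyl-3-(3-methylbut-2-enoyl)-1,3-oxazolidin-2-one | CC(C)=CC(=O)N1[C@@H](Cc2ccccc2)COC1=O | intermediate
13 | methyl (2E)-4-bromo-2-methylbut-2-enoate | COC(=O)/C(C)=C/CBr | starting material
14 | sodium (1Z)-1-[(4S)-4-benzyl-2-oxo-1,3-oxazolidin-3-yl]-3-methylbuta-1,3-dien-1-olate | C=C(C)/C=C(\[O-])N1[C@@H](Cc2ccccc2)COC1=O.[Na+] | intermediate
15 | methyl (2E,5S)-5-{[(4S)-4-benzyl-2-oxo-1,3-oxazolidin-3-yl]carbonyl}-2,6-dimethylhepta-2,6-dienoate | C=C(C)[C@H](C/C=C(\C)C(=O)OC)C(=O)N1[C@@H](Cc2ccccc2)COC1=O | intermediate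
16 | methyl (2E,5S)-5-(hydroxymethyl)-2,6-dimethylhepta-2,6-dienoate | C=C(C)[C@H](C/C=C(\C)C(=O)OC)CO | intermediate
17 | methyl (2E,5S)-5-(iodomethyl)-2,6-dimethylhepta-2,6-dienoate | C=C(C)[C@H](C/C=C(\C)C(=O)OC)CI | intermediate
18 | disodium 6-benzoyl-2,2-dimethyl-2H-chromene-5,7-bis(olate) | O=C(c1ccccc1)c1c([O-])cc2OC(C)(C)C=Cc2c1[O-].[Na+].[Na+] | intermediate
19 | methyl (2E,5R)-5-[(6-benzoyl-5,7-dihydroxy-2,2-dimethyl-2H-chromen-8-yl)methyl]-2,6-dimethylhepta-2,6-dienoate | C=C(C)[C@H](C/C=C(\C)C(=O)OC)Cc1c(O)c(C(=O)c2ccccc2)c(O)c2C=CC(C)(C)Oc12 | intermediate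
20 | 3-methylbut-2-en-1-yl acetate (prenyl acetate) | CC(C)=CCOC(C)=O | starting material
21 | methyl (2E,5R)-5-{[(8S)-6-benzoyl-7-hydroxy-2,2-dimethyl-8-(3-methylbut-2-en-1-yl)-5-oxo-5,8-dihydro-2H-chromen-8-yl]methyl}-2,6-dimethylhepta-2,6-dienoate | C=C(C)[C@H](C/C=C(\C)C(=O)OC)C[C@@]1(CC=C(C)C)C(O)=C(C(=O)c2ccccc2)C(=O)C2=C1OC(C)(C)C=C2 | intermediate
22 | (2E,5R)-5-{[(8S)-6-benzoyl-7-hydroxy-2,2-dimethyl-8-(3-methylbut-2-en-1-yl)-5-oxo-5,8-dihydro-2H-chromen-8-yl]methyl}-2,6-dimethylhepta-2,6-dienoic acid (CNP0333091.1) | C=C(C)[C@H](C/C=C(\C)C(=O)O)C[C@@]1(CC=C(C)C)C(O)=C(C(=O)c2ccccc2)C(=O)C2=C1OC(C)(C)C=C2 | target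

Total step count: 12
Longest linear sequence: 8 steps (steps 1 to 5, then 10 to 12)

Steps most likely to fail

Step 10. The ambident phenoxide may be alkylated on oxygen instead of carbon, and substitution at the β-branched primary iodide may be slow enough for base-induced elimination to compete. The fallback replaces the substitution by an sp2–sp3 Negishi cross-coupling and sets out from 8 and 17. Compound 8 is iodinated at C8 with N-iodosuccinimide in MeCN at −20 °C to (5,7-dihydroxy-8-iodo-2,2-dimethyl-2H-chromen-6-yl)(phenyl)methanone F1. Compound 17 is converted with zinc dust and LiCl in THF into iodo[(2S,4E)-6-methoxy-5-methyl-6-oxo-2-(prop-1-en-2-yl)hex-4-en-1-yl]zinc F2. Slow addition of F2 to F1 with Pd(OAc)2 and SPhos in THF at 25 °C should give 19, where the route is rejoined.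

Step 11. Facial selection at C8 by the chiral catalyst may be poor, and attack at the substituted allyl terminus or on oxygen may compete. The fallback gives up catalyst control and sets out from 19. Stoichiometric alkylation with prenyl bromide and NaOMe in MeOH at 0 °C should give 21 together with its C8 epimer, methyl (2E,5R)-5-{[(8R)-6-benzoyl-7-hydroxy-2,2-dimethyl-8-(3-methylbut-2-en-1-yl)-5-oxo-5,8-dihydro-2H-chromen-8-yl]methyl}-2,6-dimethylhepta-2,6-dienoate F3. The two diastereomers are separated by preparative HPLC, and the route is rejoined at 21.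

Step 7. The dienolate may add to the γ-bromo enoate in a conjugate fashion and close a cyclopropane, or attack in an SN2′ sense, instead of displacing bromide directly. The fallback builds the enoate after the alkylation and sets out from 12. The same sodium dienolate is alkylated with allyl bromide to (4S)-4-benzyl-3-[(2S)-2-(prop-1-en-2-yl)pent-4-enoyl]-1,3-oxazolidin-2-one F4. Cross-metathesis of the terminal alkene of F4 with excess methyl methacrylate, using the second-generation Hoveyda–Grubbs catalyst (H2IMes)Cl2Ru=CH(C6H4-2-OiPr) in CH2Cl2 at 40 °C, should give the E enoate 15, where the route is rejoined.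

Further compounds
F1 | step 10 | (5,7-dihydroxy-8-iodo-2,2-dimethyl-2H-chromen-6-yl)(phenyl)methanone | O=C(c1ccccc1)c1c(O)c(I)c2OC(C)(C)C=Cc2c1O
F2 | step 10 | iodo[(2S,4E)-6-methoxy-5-methyl-6-oxo-2-(prop-1-en-2-yl)hex-4-en-1-yl]zinc | C=C(C)[C@H](C/C=C(\C)C(=O)OC)C[Zn]I
F3 | step 11 | methyl (2E,5R)-5-{[(8R)-6-benzoyl-7-hydroxy-2,2-dimethyl-8-(3-methylbut-2-en-1-yl)-5-oxo-5,8-dihydro-2H-chromen-8-yl]methyl}-2,6-dimethylhepta-2,6-dienoate | C=C(C)[C@H](C/C=C(\C)C(=O)OC)C[C@]1(CC=C(C)C)C(O)=C(C(=O)c2ccccc2)C(=O)C2=C1OC(C)(C)C=C2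
F4 | step 7 | (4S)-4-benzyl-3-[(2S)-2-(prop-1-en-2-yl)pent-4-enoyl]-1,3-oxazolidin-2-one | C=C(C)[C@H](CC=C)C(=O)N1[C@@H](Cc2ccccc2)COC1=O
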